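The five-membered ring of the cyclopenta[c]pyran (C4a, C5, C6, C7, C7a) carries a single carbon substituent, the formyl carbon on C7, next to fusion carbon C7a. This is read as a carbon atom extruded from a benzene ring: an isochromene ortho-quinone diazide (C7 diazo, C8 carbonyl) undergoes photochemical Wolff ring contraction, methanol captures the ketene as the C7 ester, and loss of methanol from the C1 acetal aromatises the pseudoazulene, all in one operation. The precursor is a 7-diazo-1-methoxy-1H-isochromen-8-one bearing the silylated (S)-side chain at C4, assembled by arylating a geranial-derived ester with a nitrated salicylaldehyde.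

Key step: step 13

Assumption: geranial is used as the pure (E)-aldehyde; the (S)-phosphoric acid is taken to deliver allyl to the Si face of the enal (mirror image of the sense known for the (R)-acid), to be confirmed on the first carbinol; the auxiliary acetal carbons and C1 of the isochromene are carried as epimer mixtures because all of them are erased before the target.

Step 1
Reactants: 1 geranial [(2E)-3,7-dimethylocta-2,6-dienal]; 2 allylboronic acid pinacol ester
Product: 3 (4S,5E)-6,10-dimethylundeca-1,5,9-trien-4-ol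
Conditions: (S)-3,3′-bis(2,4,6-triisopropylphenyl)-1,1′-binaphthyl-2,2′-diyl hydrogen phosphate [(S)-TRIP, 5 mol%], 4 Å MS, toluene, −30 °C; aqueous work-up
Reagents that add atoms: none
Why: Brønsted acid-catalysed asymmetric allylboration, in which the chiral phosphoric acid organises a chair six-membered transition state (P–OH to a boronate oxygen, P=O to the formyl hydrogen) and the (S)-acid should leave the Si face of the enal open, so that the new carbinol centre C4 is S while the E geometry of the enal is untouched.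

Step 2
Reactants: 3 (4S,5E)-6,10-dimethylundeca-1,5,9-trien-4-ol
Product: 4 (4S,5E)-4-(tert-butyldimethylsilyloxy)-6,10-dimethylundeca-1,5,9-triene (TBSO = tert-butyldimethylsilyloxy below)
Conditions: TBSCl, imidazole, DMF, rt
Reagents that add atoms: tert-butyldimethylsilyl chloride, CC(C)(C)[Si](C)(C)Cl
Why: Silylation of a secondary alcohol through the N-silylimidazolium species, which does not touch the stereocentre and gives an ether that lasts until fluoride is applied in step 16.

Step 3
Reactants: 4 (4S,5E)-4-(TBSO)-6,10-dimethylundeca-1,5,9-triene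
Product: 6 (4S,5E)-4-(TBSO)-6,10-dimethylundeca-5,9-dien-1-ol, via B-alkyl-9-BBN adduct 5 (not isolated)
Conditions: 9-BBN-H, THF, 0 °C → rt; then NaOH (aq.), H2O2, 0 °C
Reagents that add atoms: hydrogen peroxide, OO
Why: Hydroboration–oxidation, in which the bulky dialkylborane adds anti-Markovnikov to the monosubstituted terminal alkene far faster than to either trisubstituted alkene and alkaline peroxide then replaces boron by hydroxyl while the silyl ether survives.

Step 4
Reactants: 6 (4S,5E)-4-(TBSO)-6,10-dimethylundeca-5,9-dien-1-ol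
Product: 7 (4S,5E)-4-(TBSO)-6,10-dimethylundeca-5,9-dienoic acid
Conditions: 2,2,6,6-tetramethylpiperidin-1-oxyl (TEMPO, cat.), PhI(OAc)2, MeCN/H2O, rt
Reagents that add atoms: water, O
Why: Oxoammonium (TEMPO)-catalysed oxidation with PhI(OAc)2 as terminal oxidant takes the primary alcohol through the aldehyde hydrate to the acid without touching the trisubstituted alkenes or the silyl ether.

Step 5
Reactants: 7 (4S,5E)-4-(TBSO)-6,10-dimethylundeca-5,9-dienoic acid
Product: 8 methyl (4S,5E)-4-(TBSO)-6,10-dimethylundeca-5,9-dienoate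
Conditions: MeI, K2CO3, DMF, rt
Reagents that add atoms: iodomethane, CI
Why: SN2 O-alkylation of the carboxylate under mild carbonate base, with no risk to the γ-silyloxy stereocentre.

Step 6
Reactants: 9 2-bromo-6-hydroxybenzaldehyde
Product: 10 6-bromo-2-hydroxy-3-nitrobenzaldehyde
Conditions: HNO3 (70%, 1.05 equiv), AcOH, 10 °C
Reagents that add atoms: nitric acid, O[N+](=O)[O-]
Why: Electrophilic aromatic nitration of a phenol, in which the position ortho to OH and para to Br should be preferred because the competing position para to OH is flanked by bromine; the minor isomer is removed by chromatography at this inexpensive first stage.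

Step 7
Reactants: 10 6-bromo-2-hydroxy-3-nitrobenzaldehyde
Product: 12 1-bromo-2-(dimethoxymethyl)-3-(1-ethoxyethoxy)-4-nitrobenzene, via acetal phenol 11 (not isolated)
Conditions: CH(OMe)3, pyridinium p-toluenesulfonate (PPTS, cat.), MeOH, 50 °C; evaporate; ethyl vinyl ether, PPTS, CH2Cl2, rt
Reagents that add atoms: trimethyl orthoformate, COC(OC)OC; ethyl vinyl ether, C=COCC
Why: Acid-catalysed acetalisation driven by the orthoformate followed by acid-catalysed addition of the phenol to the vinyl ether gives two masks that resist enolates and hydride and are both released by one mild acid treatment in step 10 (the new acetal centre is stereorandom and is removed there).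

Step 8
Reactants: 8 methyl (4S,5E)-4-(TBSO)-6,10-dimethylundeca-5,9-dienoate; 12 1-bromo-2-(dimethoxymethyl)-3-(1-ethoxyethoxy)-4-nitrobenzene
Product: 15 methyl (4S,5E)-2-[2-(dimethoxymethyl)-3-(1-ethoxyethoxy)-4-nitrophenyl]-4-(TBSO)-6,10-dimethylundeca-5,9-dienoate, via lithium enolate 13 (not isolated), via chlorozinc enolate 14 (not isolated)
Conditions: LiN(i-Pr)2, THF, −78 °C; ZnCl2, −78 °C → rt; then 12, Pd(dba)2 [bis(dibenzylideneacetone)palladium, 3 mol%], P(t-Bu)3 (3 mol%), rt → 50 °C
Reagents that add atoms: none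
Why: Pd-catalysed α-arylation of an ester zinc enolate (Negishi-type coupling) by oxidative addition of the para-nitro-activated C–Br bond to zerovalent palladium, transmetalation from zinc and C–C reductive elimination, the zinc enolate being mild enough to spare the nitro group and both acetals; the benzylic centre forms as both epimers and becomes sp2 in step 10.

Step 9
Reactants: 15 methyl (4S,5E)-2-[2-(dimethoxymethyl)-3-(1-ethoxyethoxy)-4-nitrophenyl]-4-(TBSO)-6,10-dimethylundeca-5,9-dienoate
Product: 16 (4S,5E)-2-[2-(dimethoxymethyl)-3-(1-ethoxyethoxy)-4-nitrophenyl]-4-(TBSO)-6,10-dimethylundeca-5,9-dienal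
Conditions: i-Bu2AlH (1.1 equiv), CH2Cl2, −78 °C; aq. potassium sodium tartrate
Reagents that add atoms: none
Why: Partial hydride reduction of an ester, in which the tetrahedral aluminium hemiacetal, chelated by the neighbouring acetal oxygen, should persist at −78 °C until the quench and then collapse to the aldehyde, while nitro, acetals and silyl ether are inert at this temperature.

Step 10
Reactants: 16 (4S,5E)-2-[2-(dimethoxymethyl)-3-(1-ethoxyethoxy)-4-nitrophenyl]-4-(TBSO)-6,10-dimethylundeca-5,9-dienal
Product: 19 4-[(2S,3E)-2-(TBSO)-4,8-dimethylnona-3,7-dien-1-yl]-1-methoxy-7-nitro-1H-isochromen-8-ol, via free phenol 17 (not isolated), via cyclic bis-acetal 18 (not isolated)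
Conditions: PPTS (cat.), MeOH, rt; then solvent exchanged for toluene, 4 Å MS, 60 °C
Reagents that add atoms: methanol, CO
Why: Acid-catalysed transacetalisation and E1 elimination, in which methanolysis removes the ethoxyethyl group and joins the two carbonyl carbons through oxygen as a six-membered cyclic bis-acetal, and heating with removal of methanol ionises C3–OMe and expels the benzylic C4 proton to give the enol ether conjugated with the nitroarene faster than the hindered silyl ether oxygen can attack C3; C1 remains an epimer mixture.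

Step 11
Reactants: 19 4-[(2S,3E)-2-(TBSO)-4,8-dimethylnona-3,7-dien-1-yl]-1-methoxy-7-nitro-1H-isochromen-8-ol
Product: 20 7-amino-4-[(2S,3E)-2-(TBSO)-4,8-dimethylnona-3,7-dien-1-yl]-1-methoxy-1H-isochromen-8-ol
Conditions: Na2S2O4, NaHCO3, THF/H2O, rt
Reagents that add atoms: none
Why: Dithionite reduction of an aromatic nitro group by electron transfer in bicarbonate buffer leaves the alkenes, the enol ether–acetal and the silyl ether untouched, where catalytic hydrogenation or acidic metals would not.

Step 12
Reactants: 20 7-amino-4-[(2S,3E)-2-(TBSO)-4,8-dimethylnona-3,7-dien-1-yl]-1-methoxy-1H-isochromen-8-ol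
Product: 21 7-diazo-4-[(2S,3E)-2-(TBSO)-4,8-dimethylnona-3,7-dien-1-yl]-1-methoxy-1H-isochromen-8(7H)-one
Conditions: t-BuONO, AcOH (1 equiv), THF, 0 °C, dark; NaHCO3 wash; used at once
Reagents that add atoms: tert-butyl nitrite, CC(C)(C)ON=O
Why: Diazotisation of an ortho-aminophenol with an alkyl nitrite (N-nitrosation, dehydration to the diazonium ion, loss of the phenolic proton) gives the neutral ortho-quinone diazide without mineral acid, so the acid-labile enol ether–acetal is kept.

Step 13
Reactants: 21 7-diazo-4-[(2S,3E)-2-(TBSO)-4,8-dimethylnona-3,7-dien-1-yl]-1-methoxy-1H-isochromen-8(7H)-one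
Product: 24 methyl 4-[(2S,3E)-2-(TBSO)-4,8-dimethylnona-3,7-dien-1-yl]cyclopenta[c]pyran-7-carboxylate, via ketene 22 (not isolated), via cyclopentadiene ester 23 (not isolated)
Conditions: hν (365 nm LED), MeOH (degassed, 5 mM), 0 °C; then Et3N (2 equiv), rt
Reagents that add atoms: methanol, CO
Why: Excitation of the diazide expels N2 and the ring bond C8–C8a migrates to the diazo carbon C7 (concerted or through the singlet ketocarbene), so C8 is pushed out as a ketene on a new five-membered ring made of the former C4a, C5, C6, C7 and C8a; methanol adds to the ketene to give the cyclopentadiene methyl ester, whose acidic ring C–H is removed by Et3N, and the cyclopentadienide expels methoxide from the adjacent acetal carbon C1 (E1cB) to give the 10-electron cyclopenta[c]pyran. The closest known reaction type is the photochemical Wolff ring contraction of benzo- and naphtho-fused ortho-quinone diazides to cyclopentadiene- and indene-carboxylic acid derivatives, followed by a fulvene-type elimination. The five-membered ring arises by a 1,2-shift (ring contraction) and not by a cyclisation, and no stereocentre is created, the C1 epimers converging on one product. The step needs the carboxyl carbon on C7 and not on C5, which is fixed because the diazo carbon can only receive the fusion carbon that was bonded to the carbonyl carbon; it also needs rearrangement to outrun O–H insertion of the carbene, which the s-cis geometry locked in the ring should secure. High dilution and full photolysis before the base is added keep the nucleophilic product from azo coupling with unreacted diazide, and the isolated alkenes do not absorb at 365 nm.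

Step 14
Reactants: 24 methyl 4-[(2S,3E)-2-(TBSO)-4,8-dimethylnona-3,7-dien-1-yl]cyclopenta[c]pyran-7-carboxylate
Product: 25 {4-[(2S,3E)-2-(TBSO)-4,8-dimethylnona-3,7-dien-1-yl]cyclopenta[c]pyran-7-yl}methanol
Conditions: i-Bu2AlH (2.5 equiv), CH2Cl2, −78 → −20 °C; aq. potassium sodium tartrate, NaHCO3; crude used at once
Reagents that add atoms: none
Why: Hydride reduction of the ester to the primary alcohol, for which the vinylogous carbonate character of the ester demands excess reagent and warming to −20 °C; because the carbinol ionises easily to a pyrylium-stabilised cation it is worked up under buffered conditions and oxidised without storage.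

Step 15
Reactants: 25 {4-[(2S,3E)-2-(TBSO)-4,8-dimethylnona-3,7-dien-1-yl]cyclopenta[c]pyran-7-yl}methanol
Product: 26 4-[(2S,3E)-2-(TBSO)-4,8-dimethylnona-3,7-dien-1-yl]cyclopenta[c]pyran-7-carbaldehyde
Conditions: MnO2 (activated, excess), CH2Cl2, rt
Reagents that add atoms: none
Why: MnO2 oxidation of an activated (benzylic-type) primary alcohol on the electron-rich five-membered ring stops at the aldehyde and ignores the silyl ether and the isolated alkenes.

Step 16
Reactants: 26 4-[(2S,3E)-2-(TBSO)-4,8-dimethylnona-3,7-dien-1-yl]cyclopenta[c]pyran-7-carbaldehyde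
Product: 27 4-[(2S,3E)-2-hydroxy-4,8-dimethylnona-3,7-dien-1-yl]cyclopenta[c]pyran-7-carbaldehyde
Conditions: Bu4NF, AcOH (1:1), THF, rt
Reagents that add atoms: none
Why: Fluoride-induced Si–O cleavage with acetic acid as buffer, so that no free alkoxide or hydroxide adds to the electrophilic pyran carbons C1 and C3, and the C–O bond at the stereocentre is not broken.

Step 17
Reactants: 27 4-[(2S,3E)-2-hydroxy-4,8-dimethylnona-3,7-dien-1-yl]cyclopenta[c]pyran-7-carbaldehyde
Product: 28 (2S,3E)-1-(7-formylcyclopenta[c]pyran-4-yl)-4,8-dimethylnona-3,7-dien-2-yl acetate (CNP0325919.1)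
Conditions: Ac2O, pyridine, 4-(dimethylamino)pyridine (cat.), CH2Cl2, 0 °C → rt
Reagents that add atoms: acetic anhydride, CC(=O)OC(C)=O
Why: Nucleophile-catalysed acylation of the secondary allylic alcohol proceeds with retention, since only the O–H bond reacts.

Compound list
1 | geranial, (2E)-3,7-dimethylocta-2,6-dienal | CC(C)=CCC/C(C)=C/C=O | starting material
2 | allylboronic acid pinacol ester | C=CCB1OC(C)(C)C(C)(C)O1 | starting material
3 | (4S,5E)-6,10-dimethylundeca-1,5,9-trien-4-ol | C=CC[C@H](O)/C=C(\C)CCC=C(C)C | intermediate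
4 | (4S,5E)-4-(tert-butyldimethylsilyloxy)-6,10-dimethylundeca-1,5,9-triene | C=CC[C@H](O[Si](C)(C)C(C)(C)C)/C=C(\C)CCC=C(C)C | intermediate
5 | B-[(4S,5E)-4-(TBSO)-6,10-dimethylundeca-5,9-dien-1-yl]-9-borabicyclo[3.3.1]nonane | C1CCC2CCCC1B2CCC[C@H](O[Si](C)(C)C(C)(C)C)/C=C(\C)CCC=C(C)C | intermediate
6 | (4S,5E)-4-(TBSO)-6,10-dimethylundeca-5,9-dien-1-ol | OCCC[C@H](O[Si](C)(C)C(C)(C)C)/C=C(\C)CCC=C(C)C | intermediate
7 | (4S,5E)-4-(TBSO)-6,10-dimethylundeca-5,9-dienoic acid | OC(=O)CC[C@H](O[Si](C)(C)C(C)(C)C)/C=C(\C)CCC=C(C)C | intermediate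
8 | methyl (4S,5E)-4-(TBSO)-6,10-dimethylundeca-5,9-dienoate | COC(=O)CC[C@H](O[Si](C)(C)C(C)(C)C)/C=C(\C)CCC=C(C)C | intermediate
9 | 2-bromo-6-hydroxybenzaldehyde | O=Cc1c(O)cccc1Br | starting material
10 | 6-bromo-2-hydroxy-3-nitrobenzaldehyde | O=Cc1c(O)c([N+](=O)[O-])ccc1Br | intermediate
11 | 3-bromo-2-(dimethoxymethyl)-6-nitrophenol | COC(OC)c1c(O)c([N+](=O)[O-])ccc1Br | intermediate
12 | 1-bromo-2-(dimethoxymethyl)-3-(1-ethoxyethoxy)-4-nitrobenzene (racemic at the acetal carbon) | CCOC(C)Oc1c([N+](=O)[O-])ccc(Br)c1C(OC)OC | intermediate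
13 | lithium enolate of ester 8 | COC(O[Li])=CC[C@H](O[Si](C)(C)C(C)(C)C)/C=C(\C)CCC=C(C)C | intermediate
14 | chlorozinc enolate of ester 8 | COC(O[Zn]Cl)=CC[C@H](O[Si](C)(C)C(C)(C)C)/C=C(\C)CCC=C(C)C | intermediate
15 | methyl (4S,5E)-2-[2-(dimethoxymethyl)-3-(1-ethoxyethoxy)-4-nitrophenyl]-4-(TBSO)-6,10-dimethylundeca-5,9-dienoate (epimers at C2 and at the acetal carbon) | COC(=O)C(C[C@H](O[Si](C)(C)C(C)(C)C)/C=C(\C)CCC=C(C)C)c1ccc([N+](=O)[O-])c(OC(C)OCC)c1C(OC)OC | intermediate
16 | (4S,5E)-2-[2-(dimethoxymethyl)-3-(1-ethoxyethoxy)-4-nitrophenyl]-4-(TBSO)-6,10-dimethylundeca-5,9-dienal (same epimer mixture) | O=CC(C[C@H](O[Si](C)(C)C(C)(C)C)/C=C(\C)CCC=C(C)C)c1ccc([N+](=O)[O-])c(OC(C)OCC)c1C(OC)OC | intermediate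
17 | (4S,5E)-2-[2-(dimethoxymethyl)-3-hydroxy-4-nitrophenyl]-4-(TBSO)-6,10-dimethylundeca-5,9-dienal | O=CC(C[C@H](O[Si](C)(C)C(C)(C)C)/C=C(\C)CCC=C(C)C)c1ccc([N+](=O)[O-])c(O)c1C(OC)OC | intermediate
18 | 4-[(2S,3E)-2-(TBSO)-4,8-dimethylnona-3,7-dien-1-yl]-1,3-dimethoxy-7-nitro-3,4-dihydro-1H-isochromen-8-ol (ring epimers) | COC1OC(OC)C(C[C@H](O[Si](C)(C)C(C)(C)C)/C=C(\C)CCC=C(C)C)c2ccc([N+](=O)[O-])c(O)c21 | intermediate
19 | 4-[(2S,3E)-2-(TBSO)-4,8-dimethylnona-3,7-dien-1-yl]-1-methoxy-7-nitro-1H-isochromen-8-ol (C1 epimers) | COC1OC=C(C[C@H](O[Si](C)(C)C(C)(C)C)/C=C(\C)CCC=C(C)C)c2ccc([N+](=O)[O-])c(O)c21 | intermediate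
20 | 7-amino-4-[(2S,3E)-2-(TBSO)-4,8-dimethylnona-3,7-dien-1-yl]-1-methoxy-1H-isochromen-8-ol (C1 epimers) | COC1OC=C(C[C@H](O[Si](C)(C)C(C)(C)C)/C=C(\C)CCC=C(C)C)c2ccc(N)c(O)c21 | intermediate
21 | 7-diazo-4-[(2S,3E)-2-(TBSO)-4,8-dimethylnona-3,7-dien-1-yl]-1-methoxy-1H-isochromen-8(7H)-one (C1 epimers) | COC1OC=C(C[C@H](O[Si](C)(C)C(C)(C)C)/C=C(\C)CCC=C(C)C)C2=C1C(=O)C(=[N+]=[N-])C=C2 | intermediate
22 | 4-[(2S,3E)-2-(TBSO)-4,8-dimethylnona-3,7-dien-1-yl]-1-methoxy-7-(oxomethylidene)-1,7-dihydrocyclopenta[c]pyran (ketene) | COC1OC=C(C[C@H](O[Si](C)(C)C(C)(C)C)/C=C(\C)CCC=C(C)C)C2=C1C(=C=O)C=C2 | intermediate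
23 | methyl 4-[(2S,3E)-2-(TBSO)-4,8-dimethylnona-3,7-dien-1-yl]-1-methoxy-1,7-dihydrocyclopenta[c]pyran-7-carboxylate | COC1OC=C(C[C@H](O[Si](C)(C)C(C)(C)C)/C=C(\C)CCC=C(C)C)C2=C1C(C(=O)OC)C=C2 | intermediate
24 | methyl 4-[(2S,3E)-2-(TBSO)-4,8-dimethylnona-3,7-dien-1-yl]cyclopenta[c]pyran-7-carboxylate | CC(C)(C)[Si](C)(C)O[C@H](/C=C(\C)CCC=C(C)C)Cc1cocc2c(C(=O)OC)ccc1-2 | intermediate
25 | {4-[(2S,3E)-2-(TBSO)-4,8-dimethylnona-3,7-dien-1-yl]cyclopenta[c]pyran-7-yl}methanol | CC(C)(C)[Si](C)(C)O[C@H](/C=C(\C)CCC=C(C)C)Cc1cocc2c(CO)ccc1-2 | intermediate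
26 | 4-[(2S,3E)-2-(TBSO)-4,8-dimethylnona-3,7-dien-1-yl]cyclopenta[c]pyran-7-carbaldehyde | CC(C)(C)[Si](C)(C)O[C@H](/C=C(\C)CCC=C(C)C)Cc1cocc2c(C=O)ccc1-2 | intermediate
27 | 4-[(2S,3E)-2-hydroxy-4,8-dimethylnona-3,7-dien-1-yl]cyclopenta[c]pyran-7-carbaldehyde | O[C@H](/C=C(\C)CCC=C(C)C)Cc1cocc2c(C=O)ccc1-2 | intermediate
28 | (2S,3E)-1-(7-formylcyclopenta[c]pyran-4-yl)-4,8-dimethylnona-3,7-dien-2-yl acetate | CC(=O)O[C@H](/C=C(\C)CCC=C(C)C)Cc1cocc2c(C=O)ccc1-2 | target

Total step count: 17.
Longest linear sequence: 15 steps (steps 1–5 and 8–17, from geranial); the aryl bromide 12 is made in two steps (6 and 7).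

Steps most likely to fail

Step 13. What may go wrong: because aromatisation takes place in the irradiated solution, the electron-rich product (nucleophilic at C5) may couple with diazide not yet photolysed, and the coloured product may undergo secondary photochemistry. Fallback: contract the ring on the saturated bis-acetal and aromatise in a separate operation. It sets out from 18, isolated after the methanol stage of step 10. Na2S2O4/NaHCO3 in THF/H2O should give the aminophenol 7-amino-4-[(2S,3E)-2-(TBSO)-4,8-dimethylnona-3,7-dien-1-yl]-1,3-dimethoxy-3,4-dihydro-1H-isochromen-8-ol F1. t-BuONO/AcOH in THF should give 7-diazo-4-[(2S,3E)-2-(TBSO)-4,8-dimethylnona-3,7-dien-1-yl]-1,3-dimethoxy-3,4-dihydro-1H-isochromen-8(7H)-one F2, an ordinary benzo-fused ortho-quinone diazide without an enol ether. Irradiation at 365 nm in methanol should give methyl 4-[(2S,3E)-2-(TBSO)-4,8-dimethylnona-3,7-dien-1-yl]-1,3-dimethoxy-1,3,4,7-tetrahydrocyclopenta[c]pyran-7-carboxylate F3, which cannot aromatise under neutral conditions. PPTS in toluene at 70 °C should then remove two molecules of methanol (C3–C4 elimination, then loss of the C1 methoxy group with the C7 proton), and the route is rejoined at 24.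

Step 8. What may go wrong: proton transfer from the acidic α-(nitroaryl) ester product to the zinc enolate, or slow transmetalation at the ortho-substituted arylpalladium species, may leave the coupling incomplete. Fallback: arylate an aldehyde enolate under carbonate base, where the acidic product simply rests as its enolate; this is held in reserve because the aldehyde can self-condense. It sets out from alcohol 6. Oxidation with DMP (1,1,1-triacetoxy-1,1-dihydro-1,2-benziodoxol-3(1H)-one), NaHCO3, CH2Cl2 should give (4S,5E)-4-(TBSO)-6,10-dimethylundeca-5,9-dienal F4. Pd(OAc)2, rac-BINAP, Cs2CO3, dioxane, 80 °C should couple F4 with 12, and the route is rejoined at aldehyde 16, steps 4, 5, 8 and 9 being bypassed.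

Step 14. What may go wrong: the aluminium alkoxide or the free carbinol may ionise to the pyrylium-stabilised cation, leading to over-reduction to the 7-methyl compound or to oligomerisation; the deactivated ester may also be reduced incompletely. Fallback: bring the carboxyl carbon out of the ring contraction as an N-methoxy-N-methylamide, which is reduced to the aldehyde without passing through the carbinol. It sets out from diazide 21. Irradiation at 365 nm in MeCN containing MeNHOMe (5 equiv), then Et3N, should give 4-[(2S,3E)-2-(TBSO)-4,8-dimethylnona-3,7-dien-1-yl]-N-methoxy-N-methylcyclopenta[c]pyran-7-carboxamide F5. i-Bu2AlH in THF at −78 °C should reduce F5 through a chelated aluminium aminal that releases the aldehyde only on work-up, and the route is rejoined at 26, step 15 being bypassed.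

Further compounds
F1 | step 13 | 7-amino-4-[(2S,3E)-2-(TBSO)-4,8-dimethylnona-3,7-dien-1-yl]-1,3-dimethoxy-3,4-dihydro-1H-isochromen-8-ol | COC1OC(OC)C(C[C@H](O[Si](C)(C)C(C)(C)C)/C=C(\C)CCC=C(C)C)c2ccc(N)c(O)c21
F2 | step 13 | 7-diazo-4-[(2S,3E)-2-(TBSO)-4,8-dimethylnona-3,7-dien-1-yl]-1,3-dimethoxy-3,4-dihydro-1H-isochromen-8(7H)-one | COC1OC(OC)C(C[C@H](O[Si](C)(C)C(C)(C)C)/C=C(\C)CCC=C(C)C)C2=C1C(=O)C(=[N+]=[N-])C=C2
F3 | step 13 | methyl 4-[(2S,3E)-2-(TBSO)-4,8-dimethylnona-3,7-dien-1-yl]-1,3-dimethoxy-1,3,4,7-tetrahydrocyclopenta[c]pyran-7-carboxylate | COC1OC(OC)C(C[C@H](O[Si](C)(C)C(C)(C)C)/C=C(\C)CCC=C(C)C)C2=C1C(C(=O)OC)C=C2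
F4 | step 8 | (4S,5E)-4-(TBSO)-6,10-dimethylundeca-5,9-dienal | O=CCC[C@H](O[Si](C)(C)C(C)(C)C)/C=C(\C)CCC=C(C)C
F5 | step 14 | 4-[(2S,3E)-2-(TBSO)-4,8-dimethylnona-3,7-dien-1-yl]-N-methoxy-N-methylcyclopenta[c]pyran-7-carboxamide | CC(C)(C)[Si](C)(C)O[C@H](/C=C(\C)CCC=C(C)C)Cc1cocc2c(C(=O)N(C)OC)ccc1-2
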